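**Plan**

- Retrosynthesis: the five O-benzyl groups come off last. The C3–ring B bond is cut next (cross-coupling at a C3 enol triflate), then C3–C4 and C4–C4a together (one-carbon ring expansion), then C3′–C6c (ketone α-arylation). C2 is carried as a lactone carbonyl until after the coupling.
- Enabling feature: in the upper chroman (O1, C2, C3, C4, C4a, C8a, benzo ring A) C4 lies between ring A and the crowded ring C. Taking C4 out leaves a 6-oxygenated benzofuran-2,3-dione whose ketone carbon is C3, so C4 can arrive as the diazo carbon of a ring C aryldiazomethane.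
- Forward, part 1: ring C bromoaldehyde → lower chroman ring (α-arylation of a chroman-4-one, dehydration, hydrogenation) → hydrazone → diazo compound.
- Forward, part 2: ring expansion of the benzofurandione gives the upper pyranone ring as a 4-aryl-3-hydroxycoumarin. Then triflate, Suzuki coupling with the ring B boronate, reduction of the lactone C=O to CH2, hydrogenation, C4 epimerisation and hydrogenolysis.
- Stereochemistry: C3′ (R) from iridium/P,N-catalysed asymmetric hydrogenation of the 3-aryl-2H-chromene. C3 (R) from iridium/P,N-catalysed syn hydrogenation of the 3,4-diaryl-2H-chromene (cis). C4 (S) from base equilibration to the 3,4-trans isomer.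

Key step: step 14

**Remarks**

- Numbering: upper chroman O1, C2, C3, C4, C4a, C5–C8, C8a (ring A); ring B sits on C3. Ring C has C1c on C4, OMe on C2c, oxygen on C4c, and C6c bonded to C3′ of the lower (primed) chroman.
- Abbreviations used in names: ArC = 4-(benzyloxy)-2-[(3R)-7-(benzyloxy)chroman-3-yl]-6-methoxyphenyl; ArB = 2,3-bis(benzyloxy)-4-methoxyphenyl.
- Assumption: the C4–C1c bond is treated as a stereochemically unassigned axis. The intermediates with sp2 C4 (ring-expansion product through the 3,4-diaryl-2H-chromene) are expected as two diastereomeric rotamers and are carried as the mixture. The rotamers of the target are taken to interconvert.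
- Assumption: the four starting materials are taken as purchased.

**Route**

Step 1
Reactants: 1 1-bromo-3,5-dimethoxybenzene
Product: 2 2-bromo-4,6-dimethoxybenzaldehyde
Conditions: POCl3, DMF, 0 → 90 °C; aq. NaOAc
Reagents that add atoms: N,N-dimethylformamide, CN(C)C=O; water, O
Why: Vilsmeier–Haack formylation should occur next to bromine, para to one methoxy group and ortho to the other (the usual site for this arene), which puts the future C4 carbon between the future C6c (Br) and C2c (OMe).

Step 2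
Reactants: 2 2-bromo-4,6-dimethoxybenzaldehyde
Product: 3 2-bromo-4,6-dihydroxybenzaldehyde
Conditions: BBr3 (4 equiv), CH2Cl2, −78 °C → rt; H2O
Reagents that add atoms: none
Why: Lewis-acid cleavage of both aryl methyl ethers, which the aldehyde tolerates, frees the two phenols so that they can be differentiated in steps 3 and 4.

Step 3
Reactants: 3 2-bromo-4,6-dihydroxybenzaldehyde
Product: 4 4-(benzyloxy)-2-bromo-6-hydroxybenzaldehyde
Conditions: BnBr (1.05 equiv), KHCO3, MeCN, 60 °C
Reagents that add atoms: benzyl bromide, BrCc1ccccc1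
Why: Williamson etherification should be selective for the 4-hydroxyl, because the 6-hydroxyl is hydrogen-bonded to the aldehyde and less acidic, as is general for 2,4-dihydroxybenzaldehydes.

Step 4
Reactants: 4 4-(benzyloxy)-2-bromo-6-hydroxybenzaldehyde
Product: 5 4-(benzyloxy)-2-bromo-6-methoxybenzaldehyde
Conditions: MeI, K2CO3, DMF, 40 °C
Reagents that add atoms: iodomethane, CI
Why: Williamson methylation of the remaining chelated phenol installs the C2c methoxy group.

Step 5
Reactants: 5 4-(benzyloxy)-2-bromo-6-methoxybenzaldehyde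
Product: 6 2-[4-(benzyloxy)-2-bromo-6-methoxyphenyl]-1,3-dioxolane
Conditions: ethylene glycol, TsOH·H2O (cat.), toluene, reflux (Dean–Stark)
Reagents that add atoms: ethylene glycol, OCCO
Why: Acetalisation masks the aldehyde against the enolate of step 7 and the hydride of step 8.

Step 6
Reactants: 7 7-hydroxychroman-4-one
Product: 8 7-(benzyloxy)chroman-4-one
Conditions: BnBr, K2CO3, DMF, rt
Reagents that add atoms: benzyl bromide, BrCc1ccccc1
Why: Williamson etherification of the only phenol.

Step 7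
Reactants: 6 2-[4-(benzyloxy)-2-bromo-6-methoxyphenyl]-1,3-dioxolane; 8 7-(benzyloxy)chroman-4-one
Product: 9 7-(benzyloxy)-3-[5-(benzyloxy)-2-(1,3-dioxolan-2-yl)-3-methoxyphenyl]chroman-4-one (racemic at C3′)
Conditions: Pd(dtbpf)Cl2 (3 mol%), NaOt-Bu, THF, 70 °C
Reagents that add atoms: none
Why: Palladium-catalysed ketone α-arylation (Buchwald–Hartwig type) joins C3′ to C6c; ortho-acetal aryl bromides and chroman-4-ones are both known partners, and the new centre needs no control because it becomes sp2 in step 8.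

Step 8
Reactants: 9 7-(benzyloxy)-3-[5-(benzyloxy)-2-(1,3-dioxolan-2-yl)-3-methoxyphenyl]chroman-4-one
Product: 11 4-(benzyloxy)-2-[7-(benzyloxy)-2H-chromen-3-yl]-6-methoxybenzaldehyde, via chroman-4-ol 10 (not isolated)
Conditions: NaBH4, THF/MeOH, 0 °C; then TsOH·H2O, toluene, 80 °C; then 1 M HCl, THF, rt
Reagents that add atoms: water, O
Why: Carbonyl reduction followed by acid-catalysed E1 dehydration of the benzylic, para-oxygenated chroman-4-ol should give the conjugated 3-aryl-2H-chromene, and the same acid hydrolyses the dioxolane.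

Step 9
Reactants: 11 4-(benzyloxy)-2-[7-(benzyloxy)-2H-chromen-3-yl]-6-methoxybenzaldehyde
Product: 12 4-(benzyloxy)-2-[(3R)-7-(benzyloxy)chroman-3-yl]-6-methoxybenzaldehyde
Conditions: H2 (50 bar), [Ir(cod)Cl]2 (1 mol%), chiral phosphine–oxazoline ligand (2.2 mol%), NaB[3,5-(CF3)2C6H3]4 (3 mol%), CH2Cl2, rt
Reagents that add atoms: none
Why: Iridium/P,N-catalysed asymmetric hydrogenation of trisubstituted 3-aryl-2H-chromenes is the established enantioselective entry to isoflavans and sets C3′; the ligand enantiomer is the one that gives (R), to be assigned beforehand on a model isoflavene, and this catalyst type should leave the aryl aldehyde alone.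

Step 10
Reactants: 12 4-(benzyloxy)-2-[(3R)-7-(benzyloxy)chroman-3-yl]-6-methoxybenzaldehyde
Product: 13 (E)-hydrazone of 12, ArC–CH=N–NH2
Conditions: N2H4·H2O (10 equiv), EtOH, 70 °C
Reagents that add atoms: hydrazine, NN
Why: Condensation with excess hydrazine gives the N-unsubstituted hydrazone, and the excess together with the two ortho substituents should suppress azine formation.

Step 11
Reactants: 14 6-hydroxybenzofuran-3(2H)-one
Product: 15 6-(benzyloxy)benzofuran-3(2H)-one
Conditions: BnBr, K2CO3, DMF, rt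
Reagents that add atoms: benzyl bromide, BrCc1ccccc1
Why: The phenol is far more acidic than C2–H, so Williamson O-benzylation should be selective.

Step 12
Reactants: 15 6-(benzyloxy)benzofuran-3(2H)-one
Product: 16 6-(benzyloxy)benzofuran-2,3-dione
Conditions: SeO2 (1.2 equiv), dioxane, 90 °C; filtration, toluene azeotrope
Reagents that add atoms: selenium dioxide, O=[Se]=O
Why: Riley oxidation of the methylene group flanked by ketone and ether oxygen gives the α-keto lactone, which removes the acidic C2 hydrogens and turns C3 into a strongly electrophilic, non-enolisable ketone.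

Step 13
Reactants: 13 (E)-hydrazone of 12
Product: 17 (3R)-7-(benzyloxy)-3-[5-(benzyloxy)-2-(diazomethyl)-3-methoxyphenyl]chroman, ArC–CH=N2 (cold solution, used at once)
Conditions: activated MnO2 (10 equiv), MgSO4, CH2Cl2, 0 °C, dark; cold filtration under argon
Reagents that add atoms: none
Why: Dehydrogenation of hydrazones with MnO2 is a standard base-free route to aryldiazomethanes, and the two ortho substituents should slow azine formation long enough for immediate use.

Step 14
Reactants: 17 ArC–CH=N2; 16 6-(benzyloxy)benzofuran-2,3-dione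
Product: 19 7-(benzyloxy)-4-ArC-3-hydroxy-2H-chromen-2-one, via chromane-2,3-dione tautomer 18 (not isolated)
Conditions: Sc(OTf)3 (10 mol%), 4 Å molecular sieves, CH2Cl2, −78 → 0 °C; 17 added slowly to 16 (1.5 equiv)
Reagents that add atoms: none
Why: Proposed new method: Sc(OTf)3 binds the 1,2-dicarbonyl unit of 16, the nucleophilic diazo carbon of 17 (the future C4) adds to the ketone carbon (C3), and the diazonium alkoxide loses N2 with a 1,2-shift of the ring A carbon (C3a of the benzofurandione, C4a of the chroman) from C3 to C4, so that C3–C4 and C4–C4a form while the old aryl–carbonyl bond breaks. The closest known reaction type is the ring expansion of isatins by aryldiazomethanes to 4-aryl-3-hydroxyquinolin-2-ones, within the wider family of Lewis-acid-catalysed Tiffeneau–Demjanov-type homologations of cyclic ketones with diazoalkanes. The six-membered pyranone ring closes by enlargement of the five-membered keto lactone through this migration (no separate cyclisation), and 18 then tautomerises to the stable enol 19. No stereocentre is carried out of the step because C4 is sp2 in 19, and C3′ is a spectator. The step needs aryl over acyl migration and a single insertion: the migrating carbon is electron-rich (para to the benzyloxy group), the lactone carbonyl carbon is a poor migrating group, and the enol product offers no ketone for a second insertion. The 2,3-dione is chosen over the 3(2H)-one because it has no acidic C2 hydrogens to protonate the basic diazo carbon and its ketone is not deactivated, and 17 is added slowly to excess 16 to keep it away from the acidic enol of 19.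

Step 15
Reactants: 19 7-(benzyloxy)-4-ArC-3-hydroxy-2H-chromen-2-one
Product: 20 7-(benzyloxy)-4-ArC-2-oxo-2H-chromen-3-yl trifluoromethanesulfonate
Conditions: Tf2O, pyridine, CH2Cl2, −20 → 0 °C
Reagents that add atoms: trifluoromethanesulfonic anhydride, O=S(=O)(OS(=O)(=O)C(F)(F)F)C(F)(F)F
Why: O-Sulfonylation of the acidic enol of a 3-hydroxycoumarin gives the C3 vinyl triflate as the handle for ring B.

Step 16
Reactants: 21 2,3-dihydroxy-4-methoxybenzaldehyde
Product: 22 2,3-bis(benzyloxy)-4-methoxybenzaldehyde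
Conditions: BnBr (2.5 equiv), K2CO3, DMF, 60 °C
Reagents that add atoms: benzyl bromide, BrCc1ccccc1
Why: Twofold Williamson etherification protects the catechol in the form that the final hydrogenolysis removes.

Step 17
Reactants: 22 2,3-bis(benzyloxy)-4-methoxybenzaldehyde
Product: 24 2,3-bis(benzyloxy)-4-methoxyphenol, via aryl formate 23 (not isolated)
Conditions: mCPBA, CH2Cl2, rt; then K2CO3 (cat.), MeOH
Reagents that add atoms: 3-chloroperbenzoic acid, O=C(OO)c1cccc(Cl)c1
Why: Baeyer–Villiger (Dakin-type) oxidation of the electron-rich benzaldehyde with aryl migration gives the formate, which methanolysis converts to the phenol at the future attachment carbon of ring B.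

Step 18
Reactants: 24 2,3-bis(benzyloxy)-4-methoxyphenol
Product: 25 2,3-bis(benzyloxy)-4-methoxyphenyl trifluoromethanesulfonate
Conditions: Tf2O, pyridine, CH2Cl2, 0 °C
Reagents that add atoms: trifluoromethanesulfonic anhydride, O=S(=O)(OS(=O)(=O)C(F)(F)F)C(F)(F)F
Why: Phenol triflation gives an aryl electrophile for borylation.

Step 19
Reactants: 25 2,3-bis(benzyloxy)-4-methoxyphenyl trifluoromethanesulfonate
Product: 26 2-[2,3-bis(benzyloxy)-4-methoxyphenyl]-4,4,5,5-tetramethyl-1,3,2-dioxaborolane
Conditions: B2pin2, Pd(dppf)Cl2 (5 mol%), KOAc, dioxane, 90 °C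
Reagents that add atoms: bis(pinacolato)diboron, CC1(C)OB(OC1(C)C)B1OC(C)(C)C(C)(C)O1
Why: Miyaura borylation of the aryl triflate gives the ring B nucleophile with unambiguous regiochemistry.

Step 20
Reactants: 20 7-(benzyloxy)-4-ArC-2-oxo-2H-chromen-3-yl trifluoromethanesulfonate; 26 ring B pinacol boronate
Product: 27 7-(benzyloxy)-3-ArB-4-ArC-2H-chromen-2-one
Conditions: Pd(OAc)2 (5 mol%), SPhos (10 mol%), K3PO4, toluene/H2O (10:1), 90 °C
Reagents that add atoms: none
Why: Suzuki–Miyaura coupling of a coumarin 3-triflate forms the C3–ring B bond, with a dialkylbiarylphosphine ligand chosen for the ortho-substituted partners.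

Step 21
Reactants: 27 7-(benzyloxy)-3-ArB-4-ArC-2H-chromen-2-one
Product: 28 (E)-3-[4-(benzyloxy)-2-hydroxyphenyl]-2-ArB-3-ArC-prop-2-en-1-ol (CH2OH and the phenol ring cis)
Conditions: LiAlH4, THF, 0 °C → rt
Reagents that add atoms: none
Why: Hydride reduction of the lactone to the phenol and primary allylic alcohol takes the activating C2 carbonyl down to CH2OH, as known for 3,4-diarylcoumarins; the tetrasubstituted double bond and the benzyl ethers should be inert.

Step 22
Reactants: 28 (E)-3-[4-(benzyloxy)-2-hydroxyphenyl]-2-ArB-3-ArC-prop-2-en-1-ol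
Product: 29 7-(benzyloxy)-3-ArB-4-ArC-2H-chromene
Conditions: PPh3, DIAD, THF, 0 °C → rt
Reagents that add atoms: none
Why: Intramolecular Mitsunobu etherification of the phenol with the cis-disposed primary allylic alcohol recloses the O1–C2 bond (6-exo-tet), the usual way from such diols to 3,4-diaryl-2H-chromenes.

Step 23
Reactants: 29 7-(benzyloxy)-3-ArB-4-ArC-2H-chromene
Product: 30 (3R,4R)-7-(benzyloxy)-3-ArB-4-ArC-chroman (3,4-cis)
Conditions: H2 (100 bar), [Ir(cod)Cl]2 (2.5 mol%), small chiral phosphine–oxazoline ligand (5.5 mol%), NaB[3,5-(CF3)2C6H3]4 (6 mol%), CH2Cl2, 40 °C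
Reagents that add atoms: none
Why: Iridium/P,N-catalysed asymmetric hydrogenation of an unfunctionalised tetrasubstituted cyclic aryl alkene adds H2 syn and gives the cis chroman with C3 (R) fixed by the ligand; because ring C stands perpendicular to the double bond with OMe over one face and the chromanyl group over the other, only the rotamer offering the catalyst-preferred face on its OMe side is expected to react, and the other is recovered, equilibrated by heating and resubmitted.

Step 24
Reactants: 30 (3R,4R)-7-(benzyloxy)-3-ArB-4-ArC-chroman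
Product: 31 (3R,4S)-7-(benzyloxy)-3-ArB-4-ArC-chroman (3,4-trans)
Conditions: KOt-Bu (3 equiv), DMSO, 70 °C
Reagents that add atoms: none
Why: Reversible deprotonation of the doubly benzylic C4–H (C3–H and C3′–H are only singly benzylic and should stay untouched) should equilibrate C4 to the trans isomer, in which both aryl groups can stand pseudo-axial and anti, as in the known base-mediated cis-to-trans isomerisation of 3,4-diarylchromans.

Step 25
Reactants: 31 (3R,4S)-7-(benzyloxy)-3-ArB-4-ArC-chroman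
Product: 32 (3R,4S)-3-(2,3-dihydroxy-4-methoxyphenyl)-4-{4-hydroxy-2-[(3R)-7-hydroxychroman-3-yl]-6-methoxyphenyl}chroman-7-ol (CNP0227211.1)
Conditions: H2 (1 atm), 10% Pd/C, EtOAc/MeOH, rt
Reagents that add atoms: none
Why: Hydrogenolysis removes the five benzyl ethers, while the methyl ethers, the two ring ethers (their O–CH2 carbons are not benzylic) and the three stereocentres should be unaffected.

**Compound list**

1 | 1-bromo-3,5-dimethoxybenzene | COc1cc(Br)cc(OC)c1 | starting material
2 | 2-bromo-4,6-dimethoxybenzaldehyde | COc1cc(Br)c(C=O)c(OC)c1 | intermediate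
3 | 2-bromo-4,6-dihydroxybenzaldehyde | O=Cc1c(Br)cc(O)cc1O | intermediate
4 | 4-(benzyloxy)-2-bromo-6-hydroxybenzaldehyde | O=Cc1c(Br)cc(OCc2ccccc2)cc1O | intermediate
5 | 4-(benzyloxy)-2-bromo-6-methoxybenzaldehyde | COc1cc(OCc2ccccc2)cc(Br)c1C=O | intermediate
6 | 2-[4-(benzyloxy)-2-bromo-6-methoxyphenyl]-1,3-dioxolane | COc1cc(OCc2ccccc2)cc(Br)c1C1OCCO1 | intermediate
7 | 7-hydroxychroman-4-one | O=C1CCOc2cc(O)ccc21 | starting material
8 | 7-(benzyloxy)chroman-4-one | O=C1CCOc2cc(OCc3ccccc3)ccc21 | intermediate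
9 | 7-(benzyloxy)-3-[5-(benzyloxy)-2-(1,3-dioxolan-2-yl)-3-methoxyphenyl]chroman-4-one (racemic) | O=C1C(COc2cc(OCc3ccccc3)ccc21)c1cc(OCc2ccccc2)cc(OC)c1C1OCCO1 | intermediate
10 | 7-(benzyloxy)-3-[5-(benzyloxy)-2-(1,3-dioxolan-2-yl)-3-methoxyphenyl]chroman-4-ol (diastereomer mixture, not isolated) | OC1C(COc2cc(OCc3ccccc3)ccc21)c1cc(OCc2ccccc2)cc(OC)c1C1OCCO1 | intermediate
11 | 4-(benzyloxy)-2-[7-(benzyloxy)-2H-chromen-3-yl]-6-methoxybenzaldehyde | O=Cc1c(OC)cc(OCc2ccccc2)cc1C1=Cc2ccc(OCc3ccccc3)cc2OC1 | intermediate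
12 | 4-(benzyloxy)-2-[(3R)-7-(benzyloxy)chroman-3-yl]-6-methoxybenzaldehyde | O=Cc1c(OC)cc(OCc2ccccc2)cc1[C@@H]1COc2cc(OCc3ccccc3)ccc2C1 | intermediate
13 | (E)-hydrazone of 12 | N/N=C/c1c(OC)cc(OCc2ccccc2)cc1[C@@H]1COc2cc(OCc3ccccc3)ccc2C1 | intermediate
14 | 6-hydroxybenzofuran-3(2H)-one | O=C1COc2cc(O)ccc21 | starting material
15 | 6-(benzyloxy)benzofuran-3(2H)-one | O=C1COc2cc(OCc3ccccc3)ccc21 | intermediate
16 | 6-(benzyloxy)benzofuran-2,3-dione | O=C1Oc2cc(OCc3ccccc3)ccc2C1=O | intermediate
17 | (3R)-7-(benzyloxy)-3-[5-(benzyloxy)-2-(diazomethyl)-3-methoxyphenyl]chroman | [N-]=[N+]=Cc1c(OC)cc(OCc2ccccc2)cc1[C@@H]1COc2cc(OCc3ccccc3)ccc2C1 | intermediate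
18 | 7-(benzyloxy)-4-{4-(benzyloxy)-2-[(3R)-7-(benzyloxy)chroman-3-yl]-6-methoxyphenyl}chromane-2,3-dione (C4 epimers, not isolated) | O=C1Oc2cc(OCc3ccccc3)ccc2C(c2c(OC)cc(OCc3ccccc3)cc2[C@@H]2COc3cc(OCc4ccccc4)ccc3C2)C1=O | intermediate
19 | 7-(benzyloxy)-4-{4-(benzyloxy)-2-[(3R)-7-(benzyloxy)chroman-3-yl]-6-methoxyphenyl}-3-hydroxy-2H-chromen-2-one | O=C1Oc2cc(OCc3ccccc3)ccc2C(c2c(OC)cc(OCc3ccccc3)cc2[C@@H]2COc3cc(OCc4ccccc4)ccc3C2)=C1O | intermediate
20 | 7-(benzyloxy)-4-{4-(benzyloxy)-2-[(3R)-7-(benzyloxy)chroman-3-yl]-6-methoxyphenyl}-2-oxo-2H-chromen-3-yl trifluoromethanesulfonate | O=C1Oc2cc(OCc3ccccc3)ccc2C(c2c(OC)cc(OCc3ccccc3)cc2[C@@H]2COc3cc(OCc4ccccc4)ccc3C2)=C1OS(=O)(=O)C(F)(F)F | intermediate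
21 | 2,3-dihydroxy-4-methoxybenzaldehyde | COc1ccc(C=O)c(O)c1O | starting material
22 | 2,3-bis(benzyloxy)-4-methoxybenzaldehyde | COc1ccc(C=O)c(OCc2ccccc2)c1OCc1ccccc1 | intermediate
23 | 2,3-bis(benzyloxy)-4-methoxyphenyl formate (not isolated) | COc1ccc(OC=O)c(OCc2ccccc2)c1OCc1ccccc1 | intermediate
24 | 2,3-bis(benzyloxy)-4-methoxyphenol | COc1ccc(O)c(OCc2ccccc2)c1OCc1ccccc1 | intermediate
25 | 2,3-bis(benzyloxy)-4-methoxyphenyl trifluoromethanesulfonate | COc1ccc(OS(=O)(=O)C(F)(F)F)c(OCc2ccccc2)c1OCc1ccccc1 | intermediate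
26 | 2-[2,3-bis(benzyloxy)-4-methoxyphenyl]-4,4,5,5-tetramethyl-1,3,2-dioxaborolane | COc1ccc(B2OC(C)(C)C(C)(C)O2)c(OCc2ccccc2)c1OCc1ccccc1 | intermediate
27 | 7-(benzyloxy)-3-[2,3-bis(benzyloxy)-4-methoxyphenyl]-4-{4-(benzyloxy)-2-[(3R)-7-(benzyloxy)chroman-3-yl]-6-methoxyphenyl}-2H-chromen-2-one | COc1ccc(C2=C(c3c(OC)cc(OCc4ccccc4)cc3[C@@H]3COc4cc(OCc5ccccc5)ccc4C3)c3ccc(OCc4ccccc4)cc3OC2=O)c(OCc2ccccc2)c1OCc1ccccc1 | intermediate
28 | (E)-3-[4-(benzyloxy)-2-hydroxyphenyl]-2-[2,3-bis(benzyloxy)-4-methoxyphenyl]-3-{4-(benzyloxy)-2-[(3R)-7-(benzyloxy)chroman-3-yl]-6-methoxyphenyl}prop-2-en-1-ol | COc1ccc(/C(CO)=C(/c2ccc(OCc3ccccc3)cc2O)c2c(OC)cc(OCc3ccccc3)cc2[C@@H]2COc3cc(OCc4ccccc4)ccc3C2)c(OCc2ccccc2)c1OCc1ccccc1 | intermediate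
29 | 7-(benzyloxy)-3-[2,3-bis(benzyloxy)-4-methoxyphenyl]-4-{4-(benzyloxy)-2-[(3R)-7-(benzyloxy)chroman-3-yl]-6-methoxyphenyl}-2H-chromene | COc1ccc(C2=C(c3c(OC)cc(OCc4ccccc4)cc3[C@@H]3COc4cc(OCc5ccccc5)ccc4C3)c3ccc(OCc4ccccc4)cc3OC2)c(OCc2ccccc2)c1OCc1ccccc1 | intermediate
30 | (3R,4R)-7-(benzyloxy)-3-[2,3-bis(benzyloxy)-4-methoxyphenyl]-4-{4-(benzyloxy)-2-[(3R)-7-(benzyloxy)chroman-3-yl]-6-methoxyphenyl}chroman (cis) | COc1ccc([C@@H]2COc3cc(OCc4ccccc4)ccc3[C@@H]2c2c(OC)cc(OCc3ccccc3)cc2[C@@H]2COc3cc(OCc4ccccc4)ccc3C2)c(OCc2ccccc2)c1OCc1ccccc1 | intermediate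
31 | (3R,4S)-7-(benzyloxy)-3-[2,3-bis(benzyloxy)-4-methoxyphenyl]-4-{4-(benzyloxy)-2-[(3R)-7-(benzyloxy)chroman-3-yl]-6-methoxyphenyl}chroman (trans) | COc1ccc([C@@H]2COc3cc(OCc4ccccc4)ccc3[C@H]2c2c(OC)cc(OCc3ccccc3)cc2[C@@H]2COc3cc(OCc4ccccc4)ccc3C2)c(OCc2ccccc2)c1OCc1ccccc1 | intermediate
32 | (3R,4S)-3-(2,3-dihydroxy-4-methoxyphenyl)-4-{4-hydroxy-2-[(3R)-7-hydroxychroman-3-yl]-6-methoxyphenyl}chroman-7-ol | COc1ccc([C@@H]2COc3cc(O)ccc3[C@H]2c2c(OC)cc(O)cc2[C@@H]2COc3cc(O)ccc3C2)c(O)c1O | target

**Step count and risks**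

Total steps: 25. Longest linear sequence: 18 steps (steps 1–5, 7–10, 13–15 and 20–25).

Step 14 (the proposed new method) is the main risk. The hindered, electron-rich diazo compound may lose N2 by acid-induced decomposition or azine formation faster than it adds to C3. The tetrahedral adduct may also close to the spiro-epoxide instead of rearranging, or the acyl carbon may migrate in place of the aryl carbon. The fallback uses known reactions only, sets out from aldehyde 12 and comes back at 19. 2,4-Bis(benzyloxy)phenyllithium (from 1-bromo-2,4-bis(benzyloxy)benzene and n-BuLi, THF, −78 °C) is added to 12 to give the diarylmethanol F1. MnO2 in CH2Cl2 oxidises it to the benzophenone F2. MgBr2·OEt2 (toluene/Et2O, reflux) removes, by chelation to the ketone, only the ortho benzyl ether of ring A and gives the 2-hydroxybenzophenone F3. Esterification with (4-methoxybenzyloxy)acetic acid (DCC, DMAP) gives the aryl ester F4. Intramolecular aldol condensation (KOt-Bu, THF) then closes the pyranone as the 3-(4-methoxybenzyloxy)coumarin F5. CF3CO2H with anisole (CH2Cl2, 0 °C) cleaves the 4-methoxybenzyl ether only and returns 19. In this fallback C4–C4a comes from the aryllithium addition and C3–C4 from the aldol condensation.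

Step 23 is the next risk. The catalyst may not turn over at the crowded tetrasubstituted double bond, whose two faces are screened by the ortho groups of ring C. Facial control by the rotameric axis may also override the ligand, so that both cis series form. The fallback sets out from 29 and comes back at 30. Ionic hydrogenation (Et3SiH, CF3CO2H, CH2Cl2, 0 °C) protonates C3 to the C4 cation stabilised by the 7-benzyloxy group, and hydride then enters anti to ring B. This should give the cis chromans without any metal catalyst, but with C3 uncontrolled: 30 is formed together with its (3S,4S,3′R) diastereomer F6. The two are diastereomers because C3′ is fixed and are separated by chromatography. If the rotamers of 29 prove separable, only the rotamer leading to 30 is reduced and the other is equilibrated thermally and recycled.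

Step 12 is the third risk. The enolisable benzofuranone may couple oxidatively at C2 instead of being oxygenated, and the water formed may open the product lactone. The fallback sets out from 15 and comes back at 16. Nitrosation at C2 (isoamyl nitrite, HCl, Et2O) gives the 2-oxime F7. Oxime exchange with aqueous formaldehyde and HCl gives the ring-opened 2-aryl-2-oxoacetic acid F8. Dehydration (Ac2O, or toluene azeotrope) closes F8 to 16.

**Further compounds**

F1 | step 14 | [2,4-bis(benzyloxy)phenyl]{4-(benzyloxy)-2-[(3R)-7-(benzyloxy)chroman-3-yl]-6-methoxyphenyl}methanol | OC(c1ccc(OCc2ccccc2)cc1OCc1ccccc1)c1c(OC)cc(OCc2ccccc2)cc1[C@@H]1COc2cc(OCc3ccccc3)ccc2C1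
F2 | step 14 | [2,4-bis(benzyloxy)phenyl]{4-(benzyloxy)-2-[(3R)-7-(benzyloxy)chroman-3-yl]-6-methoxyphenyl}methanone | O=C(c1ccc(OCc2ccccc2)cc1OCc1ccccc1)c1c(OC)cc(OCc2ccccc2)cc1[C@@H]1COc2cc(OCc3ccccc3)ccc2C1
F3 | step 14 | [4-(benzyloxy)-2-hydroxyphenyl]{4-(benzyloxy)-2-[(3R)-7-(benzyloxy)chroman-3-yl]-6-methoxyphenyl}methanone | O=C(c1ccc(OCc2ccccc2)cc1O)c1c(OC)cc(OCc2ccccc2)cc1[C@@H]1COc2cc(OCc3ccccc3)ccc2C1
F4 | step 14 | 5-(benzyloxy)-2-{4-(benzyloxy)-2-[(3R)-7-(benzyloxy)chroman-3-yl]-6-methoxybenzoyl}phenyl [(4-methoxybenzyl)oxy]acetate | COc1ccc(COCC(=O)Oc2cc(OCc3ccccc3)ccc2C(=O)c2c(OC)cc(OCc3ccccc3)cc2[C@@H]2COc3cc(OCc4ccccc4)ccc3C2)cc1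
F5 | step 14 | 7-(benzyloxy)-4-{4-(benzyloxy)-2-[(3R)-7-(benzyloxy)chroman-3-yl]-6-methoxyphenyl}-3-[(4-methoxybenzyl)oxy]-2H-chromen-2-one | COc1ccc(COC2=C(c3c(OC)cc(OCc4ccccc4)cc3[C@@H]3COc4cc(OCc5ccccc5)ccc4C3)c3ccc(OCc4ccccc4)cc3OC2=O)cc1
F6 | step 23 | (3S,4S)-7-(benzyloxy)-3-[2,3-bis(benzyloxy)-4-methoxyphenyl]-4-{4-(benzyloxy)-2-[(3R)-7-(benzyloxy)chroman-3-yl]-6-methoxyphenyl}chroman | COc1ccc([C@H]2COc3cc(OCc4ccccc4)ccc3[C@H]2c2c(OC)cc(OCc3ccccc3)cc2[C@@H]2COc3cc(OCc4ccccc4)ccc3C2)c(OCc2ccccc2)c1OCc1ccccc1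
F7 | step 12 | 6-(benzyloxy)-2-(hydroxyimino)benzofuran-3(2H)-one | O=C1C(=NO)Oc2cc(OCc3ccccc3)ccc21
F8 | step 12 | 2-[4-(benzyloxy)-2-hydroxyphenyl]-2-oxoacetic acid | O=C(O)C(=O)c1ccc(OCc2ccccc2)cc1O
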